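**Conventions and assumptions.** Terpenoid atoms carry guaiane-type numbers: C1 ring-fusion CH, C2, C3, C4 quaternary, C5=C6, C7, C8, C9, C10, C11 carbinol carbon, C14 the carbon on C10, C9′ the benzylic carbon. Ar = 2,4,6-trimethoxyphenyl. Q = (5R)-5-methyl-5-[(1S)-1-Ar-3-methylbutyl]cyclopent-1-en-1-yl (its C1 is C5 of the target, its C5 is C4). Assumption: in step 1 the hand of the ferrocenyl diphosphine is the one that gives the 4S lactone.

## Analysis of the target

- **Skeleton.** The target is a 3,5-diformylphloroglucinol whose sixth ring carbon carries the benzylic methine C9′ (isobutyl-substituted). C9′ is bonded to the quaternary C4 of a hydroazulene: a cyclopentane (C1–C5) fused at C1–C5 to a cycloheptene (C1, C5–C10) whose only alkene is C5=C6.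
- **Substituents.** C4 and C10 each bear a methyl group and C7 bears a 2-hydroxypropan-2-yl group (C11).
- **Stereocentres.** There are five: C1, C4, C7 and C10 (all R) and C9′ (S). With the bicycle drawn flat, the C4 methyl, the C10 methyl and C2 lie on one face; H1, H10, the C7 side chain and C9′ lie on the other. H1 and H10 are therefore cis, and the C7 side chain is trans to the C10 methyl.
- **Sensitive groups.** The tertiary homoallylic alcohol and the trisubstituted alkene are acid-labile (ionisation, elimination, cyclo-etherification). The two aryl aldehydes exclude hydride, organometallic and enolate chemistry once they are in place. The electron-rich arene is open to electrophiles and oxidants.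
- **Difficulty.** The C4/C9′ pair is a vicinal quaternary/tertiary pair next to a 2,6-dioxygenated aryl group. The C1/C10 pair must be set on a seven-membered ring far from C4/C9′.
- **Feature used.** C1 and C10 are adjacent stereocentres, and C1 is the far terminus of the allyl unit C6–C5–C1. If C14 is a carboxyl carbon bound through oxygen to C6, the atoms C10, C14, O, C6, C5, C1 are the six-atom array of an ester-enolate Claisen rearrangement. That shift makes C1–C10, places the alkene at C5=C6 and closes the cycloheptene, because C7–C8–C9 already joins C6 to C10.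

## Retrosynthetic reasoning

**Aryl groups last (37 back to 33).** The three O–H bonds and the two aryl C–CHO bonds are cut first, through 36, 35 and 34 to trimethyl ether 33. The aldehydes cannot pass the reductions and carbanion steps, so they come last. The tertiary oxygen would ionise under Lewis-acid formylation or boron-halide ether cleavage. The forward steps therefore use bromination, bromine–lithium exchange and formylation under basic conditions, fluoride for the silyl ether, and a sulfur nucleophile for the methyl ethers.

**C10 methyl from a carboxyl (33 back to 30).** The C14 methyl is taken back through tosylate 32 and alcohol 31 to acid 30. No skeletal bond is cut; the gain is the carboxyl group that a Claisen shift leaves on C10.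

**The C1–C10 bond (30 back to 27).** This is the key disconnection. Cutting C1–C10 and rejoining C14 to an oxygen on C6 gives the seven-membered lactone 27. The cut is made here because both new stereocentres then derive from one carbinol centre (C6) and from a transition-state geometry that the tether enforces. The forward reaction must deliver C10 to the cyclopentene face that carries the C4 methyl and must place the carboxyl and C2 on the same side of the new ring.

**The lactone ring (27 back to 23 and 24).** The saturated lactone is taken back to the unsaturated lactone 26, then the C9=C10 bond is cut (ring-closing metathesis of acrylate 25), then the O–C14 ester bond (acylation of alcohol 23 with 24). This avoids a medium-ring lactonisation of a hindered hydroxy acid. It also uses the allyl group that the auxiliary alkylation puts on C7 in any case.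

**The C5–C6 bond and the C6 configuration (23 back to 10 and 20).** C5–C6 is cut between alkenyl triflate 10 and aldehyde 20. A direct alkenyl-metal addition cannot be relied on for C6. The Felkin–Anh preference of this α-branched aldehyde points to the 6R carbinol, and the suprafacial shift would then send C10 to the wrong face. C6 is therefore taken back to ketone 22 (from the epimer mixture 21), where hydride delivery under the same Felkin–Anh control gives the 6S carbinol.

**The C7 stereocentre (20 back to 11, 14 and 17).** Aldehyde 20 comes from alcohol 19 and imide 18. The C7–C8 bond is cut by an auxiliary-controlled enolate alkylation of imide 16 with 17. Imide 16 comes from acid 13 (from 11 through 12) and oxazolidinone 14.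

**The C4/C9′ pair and the cyclopentene (10 back to 1 and 2).** Triflate 10 comes from ketone 9 and phenol 8. The C1–C5 bond is cut so that C5 becomes the carbonyl of a six-membered aryl lactone (7, 6) that ties C9′ and C4 into one ring through the ortho oxygen the target keeps. In that ring the C4–methyl bond is cut (methylation trans to isobutyl, 6 from 5), then C4–C3 (alkylation of 3 with 4), then C9′–isobutyl (conjugate addition of 2 to coumarin 1). The vicinal pair is thus set by one catalyst-controlled step and one ring-controlled step, and the lactone carbonyl is used again as the C5 ketone.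

## Alternatives that were turned down

**Alternative 1:** The C7–C8 bond is cut. In the forward sense, the extended enolate of the iodo enoate A2 (ester carbon on C7, γ-proton on C5) is alkylated at C7 by the tethered primary iodide C8, closing the cycloheptene as the C7 methyl ester A1 with the alkene at C5=C6.
- For it: the ring closure is a classical alkylation, the alkene ends where it is needed, and C10 carries its real methyl group. It is stronger on step economy after ring closure, since the three-step reduction of a carboxyl to the methyl group is not needed.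
- Against it: C1 and C10 must already be in place on a cyclopentane next to the quaternary C4, with no pericyclic geometry to set them. The C7 configuration depends on the conformation of a forming seven-membered ring, and α- versus γ-alkylation of the dienolate is a further selectivity issue.
- In its place the chosen strategy offers C1 and C10 from one stereocentre (C6) in one step.

**Alternative 2:** The bonds C1–C5, C2–C3 and C3–C4 are cut. In the forward sense, the allene–yne A4 undergoes a carbonylative [2+2+1] cyclisation through its terminal alkyne and the distal allene bond, giving the bicyclic dienone A3 with both rings formed at once.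
- For it: it is clearly stronger in bonds and rings formed per step and in convergence.
- Against it: the quaternary C4 would be created at a fully substituted allene terminus that bears the bulky benzylic group, and its configuration would have to come from allene axial chirality next to C9′. A3 also carries a C3 ketone and a C1=C2 alkene that the target lacks. Removing them costs several steps and sets C1 late by a reduction whose facial outcome is not fixed by anything nearby.
- In its place the chosen strategy offers a C4/C9′ pair fixed before the rings are joined and no surplus functionality in the bicycle.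

**Alternative 3:** The aryl bond C1′–C6′ is cut. In the forward sense, the polyanion of the 3,5-dioxo ester A6 cyclises by attack of its terminal carbanion on the ester carbonyl, and the ring aromatises to the 2-alkylphloroglucinol A5.
- For it: no methyl ethers have to be removed at the end and the phenol arrives free for mild formylation. On this point it is stronger than the chosen route, whose last step is its weakest.
- Against it: the key step does nothing for the hydroazulene, so C1, C10 and the seven-membered ring remain unsolved. The triketo chain must be built on a neopentyl-type carbon and can also close to pyrones or resorcylates. C9′ must be set without the aryl group that the chosen route uses to build the C4/C9′ pair.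
- In its place the chosen strategy spends its key step on the carbocyclic core and pays with a late ether cleavage.

Key step: step 19

## Route

Step 1
Reactants: 1 5,7-dimethoxycoumarin (5,7-dimethoxy-2H-chromen-2-one); 2 isobutylmagnesium bromide
Product: 3 (4S)-4-isobutyl-5,7-dimethoxychroman-2-one
Conditions: CuBr·SMe2 (5 mol%), chiral 1-[2-(dicyclohexylphosphino)ferrocenyl]ethyldiphenylphosphine (6 mol%), t-BuOMe, −78 °C; NH4Cl aq
Reagents that add atoms: none
Why: Copper-catalysed asymmetric conjugate addition of a Grignard reagent to a coumarin; the chiral copper–diphosphine complex selects the face of the β-carbon and so sets C9′, and the magnesium enolate is protonated on work-up.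

Step 2
Reactants: 3 (4S)-4-isobutyl-5,7-dimethoxychroman-2-one; 4 1-chloro-3-iodopropane
Product: 5 (3S,4S)-3-(3-chloropropyl)-4-isobutyl-5,7-dimethoxychroman-2-one (3,4-trans)
Conditions: LiN(iPr)2, THF, −78 °C; 4, DMPU, −78 → −30 °C
Reagents that add atoms: none
Why: Lactone enolate alkylation; only the iodide end of 4 reacts, the new chain should enter trans to isobutyl, and this centre is made planar again in step 3.

Step 3
Reactants: 5 (3S,4S)-3-(3-chloropropyl)-4-isobutyl-5,7-dimethoxychroman-2-one
Product: 6 (3R,4R)-3-(3-chloropropyl)-4-isobutyl-5,7-dimethoxy-3-methylchroman-2-one (methyl trans to isobutyl)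
Conditions: LiN(iPr)2, THF, −78 °C; MeI, −78 → −20 °C
Reagents that add atoms: iodomethane, CI
Why: Second enolate alkylation makes the quaternary C4; allylic strain and the peri methoxy group hold the isobutyl group pseudo-axial on the neighbouring carbon, so iodomethane adds to the opposite face and gives the C4/C9′ relationship of the target.

Step 4
Reactants: 6 (3R,4R)-3-(3-chloropropyl)-4-isobutyl-5,7-dimethoxy-3-methylchroman-2-one
Product: 7 (3R,4R)-3-(3-iodopropyl)-4-isobutyl-5,7-dimethoxy-3-methylchroman-2-one
Conditions: NaI, acetone, reflux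
Reagents that add atoms: sodium iodide, [Na+].[I-]
Why: Finkelstein exchange, driven by precipitation of NaCl, makes the chain end fit for iodine–lithium exchange.

Step 5
Reactants: 7 (3R,4R)-3-(3-iodopropyl)-4-isobutyl-5,7-dimethoxy-3-methylchroman-2-one
Product: 8 (2R)-2-[(1R)-1-(2-hydroxy-4,6-dimethoxyphenyl)-3-methylbutyl]-2-methylcyclopentan-1-one
Conditions: t-BuLi (2.1 equiv), Et2O–pentane, −78 → 0 °C; NH4Cl aq
Reagents that add atoms: none
Why: Parham-type anionic cyclisation of an iodoalkyl ester: iodine–lithium exchange is faster than addition to the hindered lactone carbonyl, the primary carbanion attacks C5 (5-exo), the aryloxide leaves and the C5 ketone forms without touching C4 or C9′.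

Step 6
Reactants: 8 (2R)-2-[(1R)-1-(2-hydroxy-4,6-dimethoxyphenyl)-3-methylbutyl]-2-methylcyclopentan-1-one
Product: 9 (2R)-2-methyl-2-[(1R)-1-Ar-3-methylbutyl]cyclopentan-1-one
Conditions: MeI, K2CO3, acetone, reflux
Reagents that add atoms: iodomethane, CI
Why: Williamson O-methylation of the phenoxide; any ring-closed hemiketal form of 8 is drained through the open phenoxide, and K2CO3 does not enolise the ketone.

Step 7
Reactants: 9 (2R)-2-methyl-2-[(1R)-1-Ar-3-methylbutyl]cyclopentan-1-one
Product: 10 (5R)-5-methyl-5-[(1S)-1-Ar-3-methylbutyl]cyclopent-1-en-1-yl trifluoromethanesulfonate (Q–OTf)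
Conditions: KN(SiMe3)2, THF, −78 °C; PhNTf2, −78 → 0 °C
Reagents that add atoms: N-phenylbis(trifluoromethanesulfonimide), O=S(=O)(N(c1ccccc1)S(=O)(=O)C(F)(F)F)C(F)(F)F
Why: Enol triflate formation; C1 is the only enolisable position, so the enolate and the alkenyl triflate form with a single regiochemistry.

Step 8
Reactants: 11 3-hydroxy-3-methylbutanoic acid
Product: 13 3-methyl-3-(triethylsilyloxy)butanoic acid, via triethylsilyl 3-methyl-3-(triethylsilyloxy)butanoate 12 (not isolated)
Conditions: Et3SiOTf (2.2 equiv), 2,6-lutidine, CH2Cl2, 0 °C; then K2CO3, MeOH–H2O; pH 5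
Reagents that add atoms: triethylsilyl trifluoromethanesulfonate, CC[Si](CC)(CC)OS(=O)(=O)C(F)(F)F
Why: Silylation of both oxygens followed by selective hydrolysis of the labile silyl ester; the tertiary silyl ether is kept as a bulky, non-chelating group for steps 10 and 15.

Step 9
Reactants: 13 3-methyl-3-(triethylsilyloxy)butanoic acid; 14 (4S)-4-benzyl-1,3-oxazolidin-2-one
Product: 16 (4S)-4-benzyl-3-[3-methyl-3-(triethylsilyloxy)butanoyl]-1,3-oxazolidin-2-one, via mixed pivalic anhydride 15 (not isolated)
Conditions: t-BuCOCl, Et3N, THF, −20 °C; then 14, LiCl, 25 °C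
Reagents that add atoms: pivaloyl chloride, CC(C)(C)C(Cl)=O (its atoms stay in 15 only)
Why: N-acylation of the oxazolidinone through a mixed anhydride; the hindered pivaloyl carbonyl directs attack to the wanted acyl group.

Step 10
Reactants: 16 (4S)-4-benzyl-3-[3-methyl-3-(triethylsilyloxy)butanoyl]-1,3-oxazolidin-2-one; 17 allyl iodide
Product: 18 (4S)-4-benzyl-3-{(2S)-2-[2-(triethylsilyloxy)propan-2-yl]pent-4-enoyl}-1,3-oxazolidin-2-one
Conditions: NaN(SiMe3)2, THF, −78 °C; 17, −78 → −40 °C
Reagents that add atoms: none
Why: Evans oxazolidinone alkylation; the chelated Z-enolate is attacked by the allylic iodide on the face away from the benzyl group, which sets C7, and the silyloxy group is too poor a leaving group to eliminate at this temperature.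

Step 11
Reactants: 18 (4S)-4-benzyl-3-{(2S)-2-[2-(triethylsilyloxy)propan-2-yl]pent-4-enoyl}-1,3-oxazolidin-2-one
Product: 19 (2R)-2-[2-(triethylsilyloxy)propan-2-yl]pent-4-en-1-ol
Conditions: LiBH4, H2O (1 equiv), Et2O, 0 °C
Reagents that add atoms: none
Why: Reductive cleavage of the imide gives the primary alcohol without touching C7 and returns the auxiliary.

Step 12
Reactants: 19 (2R)-2-[2-(triethylsilyloxy)propan-2-yl]pent-4-en-1-ol
Product: 20 (2S)-2-[2-(triethylsilyloxy)propan-2-yl]pent-4-enal
Conditions: Dess–Martin periodinane, NaHCO3, CH2Cl2, 0 → 25 °C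
Reagents that add atoms: none
Why: Dess–Martin oxidation under buffered, non-basic conditions gives the α-branched aldehyde without epimerising C7; it is used at once.

Step 13
Reactants: 10 Q–OTf; 20 (2S)-2-[2-(triethylsilyloxy)propan-2-yl]pent-4-enal
Product: 21 (2R)-1-Q-2-[2-(triethylsilyloxy)propan-2-yl]pent-4-en-1-ol (both C6 epimers)
Conditions: CrCl2 (5 equiv), NiCl2 (2 mol%), DMF, 25 °C
Reagents that add atoms: none
Why: Nozaki–Hiyama–Kishi coupling; zerovalent nickel inserts into the C–OTf bond and transmetallation to chromium gives a non-basic alkenyl nucleophile that forms C5–C6 without enolising the aldehyde; the Felkin–Anh sense should favour the 6R epimer, so C6 is reset in steps 14 and 15.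

Step 14
Reactants: 21 (2R)-1-Q-2-[2-(triethylsilyloxy)propan-2-yl]pent-4-en-1-ol (both C6 epimers)
Product: 22 (2S)-1-Q-2-[2-(triethylsilyloxy)propan-2-yl]pent-4-en-1-one
Conditions: Dess–Martin periodinane, NaHCO3, CH2Cl2, 0 → 25 °C
Reagents that add atoms: none
Why: Oxidation of the allylic alcohol converges both epimers on one enone; the buffer protects the C7 stereocentre next to the ketone.

Step 15
Reactants: 22 (2S)-1-Q-2-[2-(triethylsilyloxy)propan-2-yl]pent-4-en-1-one
Product: 23 (1S,2R)-1-Q-2-[2-(triethylsilyloxy)propan-2-yl]pent-4-en-1-ol (6S,7R)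
Conditions: LiBH(s-Bu)3, THF, −78 °C; NH4Cl aq
Reagents that add atoms: none
Why: Felkin–Anh 1,2-reduction; the bulky, non-chelating silyloxy-isopropyl group on C7 lies anti to the incoming hydride, which passes the C7 hydrogen and gives the 6S carbinol (hydroxyl and C8 anti); the twisted, hindered enone disfavours conjugate reduction.

Step 16
Reactants: 23 (1S,2R)-1-Q-2-[2-(triethylsilyloxy)propan-2-yl]pent-4-en-1-ol; 24 acryloyl chloride
Product: 25 (1S,2R)-1-Q-2-[2-(triethylsilyloxy)propan-2-yl]pent-4-en-1-yl prop-2-enoate
Conditions: LiN(SiMe3)2, THF, −78 °C; 24, −78 → 0 °C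
Reagents that add atoms: none
Why: O-acylation of a hindered secondary alcohol through its lithium alkoxide; C6 is not touched.

Step 17
Reactants: 25 (1S,2R)-1-Q-2-[2-(triethylsilyloxy)propan-2-yl]pent-4-en-1-yl prop-2-enoate
Product: 26 (6R,7S)-7-Q-6-[2-(triethylsilyloxy)propan-2-yl]-6,7-dihydro-5H-oxepin-2-one
Conditions: second-generation Grubbs catalyst (5 mol%), toluene (2 mM), 80 °C
Reagents that add atoms: none
Why: Ring-closing metathesis between the allyl alkene and the acrylate forms C9=C10 and the seven-membered lactone with loss of ethene; the trisubstituted cyclopentene alkene next to the quaternary C4 is too hindered to take part.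

Step 18
Reactants: 26 (6R,7S)-7-Q-6-[2-(triethylsilyloxy)propan-2-yl]-6,7-dihydro-5H-oxepin-2-one
Product: 27 (6R,7S)-7-Q-6-[2-(triethylsilyloxy)propan-2-yl]oxepan-2-one (cis lactone; 6S,7R in target numbering)
Conditions: [(Ph3P)CuH]6 (0.4 equiv), toluene, H2O (trace), 25 °C
Reagents that add atoms: none
Why: Conjugate reduction with Stryker's reagent is selective for the enoate and leaves the isolated alkene and the allylic C6–O bond alone.

Step 19
Reactants: 27 (6R,7S)-7-Q-6-[2-(triethylsilyloxy)propan-2-yl]oxepan-2-one
Product: 30 hydroazulene C14 acid (1R,4R,7R,10R,9′S; Ar on C9′; C11 triethylsilyl ether), via silyl ketene acetal 28 (not isolated), via trimethylsilyl ester 29 (not isolated)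
Conditions: LiN(iPr)2, THF, −78 °C; Me3SiCl–Et3N, −78 → 25 °C; toluene, 100 °C; then MeOH–H2O, 25 °C
Reagents that add atoms: chlorotrimethylsilane, C[Si](C)(C)Cl (its atoms stay in 28 and 29 only)
Why: LiN(iPr)2 removes a C10 proton of 27 and Me3SiCl traps the enolate on oxygen as ketene acetal 28, whose geometry is fixed by the ring (ring oxygen and C9 cis). On heating, C10 bonds to C1 of the cyclopentene while the C6–O bond breaks and the alkene moves to C5=C6, a [3,3]-sigmatropic (Ireland–Claisen) shift, and hydrolysis of silyl ester 29 gives 30. The closest known reaction type is the Claisen rearrangement of alkenyl-substituted lactone silyl ketene acetals to cycloalkene carboxylic acids. The cycloheptene (C1, C5–C10) closes by this intramolecular C1–C10 bond formation through a bridged boat transition state, the only one the C7–C8–C9 tether allows, while the lactone ring opens. C1 is controlled by C6: the shift is suprafacial, so C10 arrives on the face from which oxygen leaves, and in the 6S carbinol with C7 turned toward C1 this is the face that carries the C4 methyl, away from the benzylic group. C10 is controlled by the boat together with the fixed ketene acetal geometry, which places the carboxyl and C2 on the same side of the new ring (H1 and H10 cis). The step needs this facial selectivity and needs the shift to outrun ionisation of the allylic C–O bond; attack anti to the large C4 substituent is the matched case, and the C7 side chain, which must sit pseudo-axially in the boat, is the main cost.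

Step 20
Reactants: 30 hydroazulene C14 acid
Product: 31 hydroazulene C14 alcohol (hydroxymethyl on C10; C11 triethylsilyl ether)
Conditions: LiAlH4, THF, 0 → 25 °C
Reagents that add atoms: none
Why: Hydride reduction of the acid to the primary alcohol; silyl ether, alkene and aryl ethers are inert.

Step 21
Reactants: 31 hydroazulene C14 alcohol
Product: 32 hydroazulene C14 tosylate
Conditions: TsCl, pyridine, DMAP (cat.), CH2Cl2, 0 → 25 °C
Reagents that add atoms: 4-toluenesulfonyl chloride, Cc1ccc(cc1)S(Cl)(=O)=O
Why: Sulfonylation of the only free hydroxyl group.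

Step 22
Reactants: 32 hydroazulene C14 tosylate
Product: 33 C10-methyl hydroazulene (Ar on C9′; C11 triethylsilyl ether)
Conditions: LiBHEt3, THF, 0 → 50 °C
Reagents that add atoms: none
Why: SN2 displacement of the primary tosylate by hydride gives the C10 methyl group; no stereocentre is involved.

Step 23
Reactants: 33 C10-methyl hydroazulene
Product: 34 3,5-dibromo-2,4,6-trimethoxyphenyl analogue of 33
Conditions: NBS (2.05 equiv), CH2Cl2, −40 → 0 °C, dark
Reagents that add atoms: N-bromosuccinimide, O=C1CCC(=O)N1Br
Why: Electrophilic bromination of the two free positions of the trimethoxyarene, which should be far faster than attack of NBS on the hindered trisubstituted alkene in a non-nucleophilic solvent.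

Step 24
Reactants: 34 dibromide
Product: 35 3,5-diformyl-2,4,6-trimethoxyphenyl analogue of 33
Conditions: t-BuLi (2.1 equiv), THF, −78 °C; DMF; t-BuLi (2.1 equiv), −78 °C; DMF; NH4Cl aq
Reagents that add atoms: N,N-dimethylformamide, CN(C)C=O
Why: Bromine–lithium exchange and formylation, done twice in one flask; each aryllithium is flanked by two methoxy groups and the first formyl group stays masked as its lithium hemiaminal until work-up, so no acid touches the silyl ether or the alkene.

Step 25
Reactants: 35 dialdehyde silyl ether
Product: 36 dialdehyde with free C11 hydroxyl (trimethyl ether of the target)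
Conditions: Bu4NF, THF, 0 → 25 °C
Reagents that add atoms: none
Why: Fluoride cleaves the Si–O bond of the tertiary silyl ether under non-acidic conditions.

Step 26
Reactants: 36 trimethyl ether of the target
Product: 37 CNP0281883.3 (1R,4R,7R,10R,9′S)
Conditions: EtSNa, DMF, 100 °C; then 1 M HCl
Reagents that add atoms: none
Why: SN2 demethylation by thiolate at the methyl carbons; every methoxy group is ortho or para to a formyl group, which stabilises the leaving aryloxide, and the basic medium spares the tertiary homoallylic alcohol and the alkene.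

## Compound list

1 | 5,7-dimethoxy-2H-chromen-2-one | O=C1C=Cc2c(OC)cc(OC)cc2O1 | starting material
2 | isobutylmagnesium bromide | CC(C)C[Mg]Br | starting material
3 | (4S)-4-isobutyl-5,7-dimethoxychroman-2-one | O=C1C[C@H](CC(C)C)c2c(OC)cc(OC)cc2O1 | intermediate
4 | 1-chloro-3-iodopropane | ClCCCI | starting material
5 | (3S,4S)-3-(3-chloropropyl)-4-isobutyl-5,7-dimethoxychroman-2-one | O=C1[C@@H](CCCCl)[C@H](CC(C)C)c2c(OC)cc(OC)cc2O1 | intermediate
6 | (3R,4R)-3-(3-chloropropyl)-4-isobutyl-5,7-dimethoxy-3-methylchroman-2-one | O=C1[C@](C)(CCCCl)[C@H](CC(C)C)c2c(OC)cc(OC)cc2O1 | intermediate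
7 | (3R,4R)-3-(3-iodopropyl)-4-isobutyl-5,7-dimethoxy-3-methylchroman-2-one | O=C1[C@](C)(CCCI)[C@H](CC(C)C)c2c(OC)cc(OC)cc2O1 | intermediate
8 | (2R)-2-[(1R)-1-(2-hydroxy-4,6-dimethoxyphenyl)-3-methylbutyl]-2-methylcyclopentan-1-one | CC(C)C[C@H](c1c(O)cc(OC)cc1OC)[C@@]1(C)CCCC1=O | intermediate
9 | (2R)-2-methyl-2-[(1R)-3-methyl-1-(2,4,6-trimethoxyphenyl)butyl]cyclopentan-1-one | CC(C)C[C@H](c1c(OC)cc(OC)cc1OC)[C@@]1(C)CCCC1=O | intermediate
10 | (5R)-5-methyl-5-[(1S)-3-methyl-1-(2,4,6-trimethoxyphenyl)butyl]cyclopent-1-en-1-yl trifluoromethanesulfonate | CC(C)C[C@H](c1c(OC)cc(OC)cc1OC)[C@@]1(C)CCC=C1OS(=O)(=O)C(F)(F)F | intermediate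
11 | 3-hydroxy-3-methylbutanoic acid | CC(C)(O)CC(=O)O | starting material
12 | triethylsilyl 3-methyl-3-(triethylsilyloxy)butanoate | CC[Si](CC)(CC)OC(C)(C)CC(=O)O[Si](CC)(CC)CC | intermediate (not isolated)
13 | 3-methyl-3-(triethylsilyloxy)butanoic acid | CC[Si](CC)(CC)OC(C)(C)CC(=O)O | intermediate
14 | (4S)-4-benzyl-1,3-oxazolidin-2-one | O=C1OC[C@H](Cc2ccccc2)N1 | starting material
15 | 3-methyl-3-(triethylsilyloxy)butanoic pivalic anhydride | CC[Si](CC)(CC)OC(C)(C)CC(=O)OC(=O)C(C)(C)C | intermediate (not isolated)
16 | (4S)-4-benzyl-3-[3-methyl-3-(triethylsilyloxy)butanoyl]-1,3-oxazolidin-2-one | CC[Si](CC)(CC)OC(C)(C)CC(=O)N1[C@@H](Cc2ccccc2)COC1=O | intermediate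
17 | allyl iodide (3-iodoprop-1-ene) | C=CCI | starting material
18 | (4S)-4-benzyl-3-{(2S)-2-[2-(triethylsilyloxy)propan-2-yl]pent-4-enoyl}-1,3-oxazolidin-2-one | C=CC[C@@H](C(C)(C)O[Si](CC)(CC)CC)C(=O)N1[C@@H](Cc2ccccc2)COC1=O | intermediate
19 | (2R)-2-[2-(triethylsilyloxy)propan-2-yl]pent-4-en-1-ol | C=CC[C@@H](C(C)(C)O[Si](CC)(CC)CC)CO | intermediate
20 | (2S)-2-[2-(triethylsilyloxy)propan-2-yl]pent-4-enal | C=CC[C@@H](C(C)(C)O[Si](CC)(CC)CC)C=O | intermediate
21 | (2R)-1-Q-2-[2-(triethylsilyloxy)propan-2-yl]pent-4-en-1-ol, both C6 epimers | CC(C)C[C@H](c1c(OC)cc(OC)cc1OC)[C@@]1(C)CCC=C1C(O)[C@@H](CC=C)C(C)(C)O[Si](CC)(CC)CC | intermediate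
22 | (2S)-1-Q-2-[2-(triethylsilyloxy)propan-2-yl]pent-4-en-1-one | CC(C)C[C@H](c1c(OC)cc(OC)cc1OC)[C@@]1(C)CCC=C1C(=O)[C@@H](CC=C)C(C)(C)O[Si](CC)(CC)CC | intermediate
23 | (1S,2R)-1-Q-2-[2-(triethylsilyloxy)propan-2-yl]pent-4-en-1-ol | CC(C)C[C@H](c1c(OC)cc(OC)cc1OC)[C@@]1(C)CCC=C1[C@@H](O)[C@@H](CC=C)C(C)(C)O[Si](CC)(CC)CC | intermediate
24 | acryloyl chloride | C=CC(Cl)=O | starting material
25 | (1S,2R)-1-Q-2-[2-(triethylsilyloxy)propan-2-yl]pent-4-en-1-yl prop-2-enoate | CC(C)C[C@H](c1c(OC)cc(OC)cc1OC)[C@@]1(C)CCC=C1[C@@H](OC(=O)C=C)[C@@H](CC=C)C(C)(C)O[Si](CC)(CC)CC | intermediate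
26 | (6R,7S)-7-Q-6-[2-(triethylsilyloxy)propan-2-yl]-6,7-dihydro-5H-oxepin-2-one | CC(C)C[C@H](c1c(OC)cc(OC)cc1OC)[C@@]1(C)CCC=C1[C@H]1OC(=O)C=CC[C@H]1C(C)(C)O[Si](CC)(CC)CC | intermediate
27 | (6R,7S)-7-Q-6-[2-(triethylsilyloxy)propan-2-yl]oxepan-2-one | CC(C)C[C@H](c1c(OC)cc(OC)cc1OC)[C@@]1(C)CCC=C1[C@H]1OC(=O)CCC[C@H]1C(C)(C)O[Si](CC)(CC)CC | intermediate (precursor of the key step)
28 | trimethylsilyl ketene acetal of 27 (C10=C14 in the ring, OSiMe3 on C14) | CC(C)C[C@H](c1c(OC)cc(OC)cc1OC)[C@@]1(C)CCC=C1[C@H]1OC(O[Si](C)(C)C)=CCC[C@H]1C(C)(C)O[Si](CC)(CC)CC | intermediate (not isolated)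
29 | trimethylsilyl ester of 30 | CC(C)C[C@H](c1c(OC)cc(OC)cc1OC)[C@@]1(C)CC[C@H]2C1=C[C@H](C(C)(C)O[Si](CC)(CC)CC)CC[C@H]2C(=O)O[Si](C)(C)C | intermediate (not isolated)
30 | (1R,4R,7R,10R)-4-methyl-4-[(1S)-3-methyl-1-(2,4,6-trimethoxyphenyl)butyl]-7-[2-(triethylsilyloxy)propan-2-yl]bicyclo[5.3.0]dec-5-ene-10-carboxylic acid (guaiane numbering) | CC(C)C[C@H](c1c(OC)cc(OC)cc1OC)[C@@]1(C)CC[C@H]2C1=C[C@H](C(C)(C)O[Si](CC)(CC)CC)CC[C@H]2C(=O)O | intermediate (product of the key step)
31 | 10-(hydroxymethyl) analogue of 30 | CC(C)C[C@H](c1c(OC)cc(OC)cc1OC)[C@@]1(C)CC[C@H]2C1=C[C@H](C(C)(C)O[Si](CC)(CC)CC)CC[C@H]2CO | intermediate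
32 | 10-(4-toluenesulfonyloxymethyl) analogue of 30 | CC(C)C[C@H](c1c(OC)cc(OC)cc1OC)[C@@]1(C)CC[C@H]2C1=C[C@H](C(C)(C)O[Si](CC)(CC)CC)CC[C@H]2COS(=O)(=O)c3ccc(C)cc3 | intermediate
33 | (1R,4R,7R,10R)-4,10-dimethyl-4-[(1S)-3-methyl-1-(2,4,6-trimethoxyphenyl)butyl]-7-[2-(triethylsilyloxy)propan-2-yl]bicyclo[5.3.0]dec-5-ene | CC(C)C[C@H](c1c(OC)cc(OC)cc1OC)[C@@]1(C)CC[C@H]2C1=C[C@H](C(C)(C)O[Si](CC)(CC)CC)CC[C@H]2C | intermediate
34 | 3,5-dibromo-2,4,6-trimethoxyphenyl analogue of 33 | CC(C)C[C@H](c1c(OC)c(Br)c(OC)c(Br)c1OC)[C@@]1(C)CC[C@H]2C1=C[C@H](C(C)(C)O[Si](CC)(CC)CC)CC[C@H]2C | intermediate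
35 | 3,5-diformyl-2,4,6-trimethoxyphenyl analogue of 33 | CC(C)C[C@H](c1c(OC)c(C=O)c(OC)c(C=O)c1OC)[C@@]1(C)CC[C@H]2C1=C[C@H](C(C)(C)O[Si](CC)(CC)CC)CC[C@H]2C | intermediate
36 | 2,4,6-tri-O-methyl ether of the target | CC(C)C[C@H](c1c(OC)c(C=O)c(OC)c(C=O)c1OC)[C@@]1(C)CC[C@H]2C1=C[C@H](C(C)(C)O)CC[C@H]2C | intermediate
37 | CNP0281883.3: 2,4,6-trihydroxy-5-{(1S)-1-[(1R,4R,7R,10R)-7-(2-hydroxypropan-2-yl)-4,10-dimethylbicyclo[5.3.0]dec-5-en-4-yl]-3-methylbutyl}benzene-1,3-dicarbaldehyde (guaiane numbering) | CC(C)C[C@H](c1c(O)c(C=O)c(O)c(C=O)c1O)[C@@]1(C)CC[C@H]2C1=C[C@H](C(C)(C)O)CC[C@H]2C | target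

## Step count and least certain steps

Total: 26 steps. Longest linear sequence: 21 steps (steps 1–7 and 13–26); the aldehyde branch is steps 8–12.

**Step 19 (key step).** The most likely failure is a slow shift with competing ionisation of the allylic C6–O bond or C-silylation. The boat must carry the C7 side chain pseudo-axially and bring C10 over a cyclopentene carbon next to the quaternary centre.

Fallback: form the same C1–C10 bond by an acyclic Ireland–Claisen rearrangement, which can use a chair and has no C7 substituent in the pericyclic array, then close the ring at C5=C6 by metathesis. It sets out from triflate 10 and alcohol 19 and comes back at acid 30. Palladium-catalysed methoxycarbonylation of 10 (Pd(OAc)2, PPh3, CO, MeOH, Et3N) would give the methyl cyclopentenecarboxylate F1, and i-Bu2AlH the primary allylic alcohol F2. From 19, cross-metathesis with methyl acrylate would give the hydroxy enoate F3, hydrogenation the saturated hydroxy ester F4, Dess–Martin oxidation the aldehyde F5, Wittig methylenation the vinyl ester F6, and LiOH the vinyl acid F7. Carbodiimide esterification of F2 with F7 gives the allylic ester F8. Its silyl ketene acetal should rearrange to the methylenecyclopentyl acid F9, with C1 set by attack anti to the benzylic group on C4 and C10 by the ketene acetal geometry chosen through the enolisation solvent. Ring-closing metathesis of F9 between the exocyclic methylene on C5 and the vinyl group on C7 returns 30.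

**Step 1.** The addition may be sluggish, go 1,2, or show poor face selection, because two methoxy groups make the enoate electron-rich and the C5 methoxy group crowds the β-carbon.

Fallback: bring in the isobutyl group with the coumarin and set C9′ by hydride. In place of 1 and 2, it sets out from purchased 3,5-dimethoxyphenol F10 and ethyl 5-methyl-3-oxohexanoate F11. Pechmann condensation (MeSO3H) gives the 4-isobutylcoumarin F12, and copper hydride-catalysed asymmetric conjugate reduction (Cu(OAc)2, chiral bisphosphine, polymethylhydrosiloxane, t-BuOH) returns to the route at 3.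

**Step 15.** The risk is poor facial selectivity or competing conjugate reduction, since the ketone is flanked by two bulky groups and is part of an enone.

Fallback: use the intrinsic preference of the addition instead of correcting it by reduction. It sets out from the major 6R epimer of 21, separated after step 13. A Mitsunobu reaction with 4-nitrobenzoic acid (PPh3, diisopropyl azodicarboxylate) inverts C6 to the 6S 4-nitrobenzoate F13, and methanolysis (K2CO3, MeOH) returns 23.

**Step 24 (with step 23).** The second exchange may be incomplete, the crowded aryllithium may be protonated, or the bromination before it may stray to the alkene.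

Fallback: formylate through C–H lithiation and leave out the bromination. It sets out from 33. n-BuLi/TMEDA lithiates a position between two methoxy groups and DMF gives the monoaldehyde F14. After in-flask protection of the formyl group as its lithium α-amino alkoxide (lithium N-methylpiperazide), a second lithiation and DMF quench give 35.

**Step 26.** The cleavage may stall after one or two methyl groups, because each phenoxide formed deactivates the ring towards further SN2 attack, and the aldehydes see long heating with a nucleophile.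

Fallback: cleave the ethers by chelation-assisted Lewis-acid attack while the alcohol is still silylated, and reverse the order of the last two steps. It sets out from 35. BCl3 (CH2Cl2, −78 °C) would give the triphenol silyl ether F15, each methoxy group being next to a formyl group, and buffered HF·pyridine then removes the silyl group and gives 37.

## Further compounds

F1 | step 19 | methyl (5R)-5-methyl-5-[(1S)-3-methyl-1-(2,4,6-trimethoxyphenyl)butyl]cyclopent-1-ene-1-carboxylate | CC(C)C[C@H](c1c(OC)cc(OC)cc1OC)[C@@]1(C)CCC=C1C(=O)OC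
F2 | step 19 | {(5R)-5-methyl-5-[(1S)-3-methyl-1-(2,4,6-trimethoxyphenyl)butyl]cyclopent-1-en-1-yl}methanol | CC(C)C[C@H](c1c(OC)cc(OC)cc1OC)[C@@]1(C)CCC=C1CO
F3 | step 19 | methyl (2E,5R)-5-(hydroxymethyl)-6-methyl-6-(triethylsilyloxy)hept-2-enoate | COC(=O)/C=C/C[C@@H](C(C)(C)O[Si](CC)(CC)CC)CO
F4 | step 19 | methyl (5R)-5-(hydroxymethyl)-6-methyl-6-(triethylsilyloxy)heptanoate | COC(=O)CCC[C@@H](C(C)(C)O[Si](CC)(CC)CC)CO
F5 | step 19 | methyl (5S)-5-formyl-6-methyl-6-(triethylsilyloxy)heptanoate | COC(=O)CCC[C@@H](C(C)(C)O[Si](CC)(CC)CC)C=O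
F6 | step 19 | methyl (5R)-5-[2-(triethylsilyloxy)propan-2-yl]hept-6-enoate | COC(=O)CCC[C@@H](C(C)(C)O[Si](CC)(CC)CC)C=C
F7 | step 19 | (5R)-5-[2-(triethylsilyloxy)propan-2-yl]hept-6-enoic acid | OC(=O)CCC[C@@H](C(C)(C)O[Si](CC)(CC)CC)C=C
F8 | step 19 | allylic ester of F2 with F7 | CC(C)C[C@H](c1c(OC)cc(OC)cc1OC)[C@@]1(C)CCC=C1COC(=O)CCC[C@@H](C(C)(C)O[Si](CC)(CC)CC)C=C
F9 | step 19 | 2-methylenecyclopentyl acid (C1–C10 formed, C5=CH2, vinyl on C7) | CC(C)C[C@H](c1c(OC)cc(OC)cc1OC)[C@@]1(C)CC[C@H]([C@@H](CC[C@@H](C(C)(C)O[Si](CC)(CC)CC)C=C)C(=O)O)C1=C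
F10 | step 1 | 3,5-dimethoxyphenol | COc1cc(O)cc(OC)c1
F11 | step 1 | ethyl 5-methyl-3-oxohexanoate | CCOC(=O)CC(=O)CC(C)C
F12 | step 1 | 4-isobutyl-5,7-dimethoxy-2H-chromen-2-one | O=C1C=C(CC(C)C)c2c(OC)cc(OC)cc2O1
F13 | step 15 | (1S,2R)-1-Q-2-[2-(triethylsilyloxy)propan-2-yl]pent-4-en-1-yl 4-nitrobenzoate | CC(C)C[C@H](c1c(OC)cc(OC)cc1OC)[C@@]1(C)CCC=C1[C@@H](OC(=O)c1ccc(cc1)[N+](=O)[O-])[C@@H](CC=C)C(C)(C)O[Si](CC)(CC)CC
F14 | step 24 | 3-formyl-2,4,6-trimethoxyphenyl analogue of 33 | CC(C)C[C@H](c1c(OC)c(C=O)c(OC)cc1OC)[C@@]1(C)CC[C@H]2C1=C[C@H](C(C)(C)O[Si](CC)(CC)CC)CC[C@H]2C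
F15 | step 26 | C11 triethylsilyl ether of the target | CC(C)C[C@H](c1c(O)c(C=O)c(O)c(C=O)c1O)[C@@]1(C)CC[C@H]2C1=C[C@H](C(C)(C)O[Si](CC)(CC)CC)CC[C@H]2C
A1 | alternative 1 | hydroazulene C7 methyl ester | CC(C)C[C@H](c1c(OC)cc(OC)cc1OC)[C@@]1(C)CC[C@H]2C1=C[C@H](C(=O)OC)CC[C@H]2C
A2 | alternative 1 | iodo enoate (acrylate on C5, iodide on C8; C5 epimers) | CC(C)C[C@H](c1c(OC)cc(OC)cc1OC)[C@@]1(C)CC[C@H]([C@H](C)CCI)C1/C=C/C(=O)OC
A3 | alternative 2 | bicyclo[5.3.0]decadienone with C3 ketone | CC(C)C[C@H](c1c(OC)cc(OC)cc1OC)[C@@]1(C)C(=O)C=C2C1=C[C@H](C(C)(C)O[Si](CC)(CC)CC)CC[C@H]2C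
A4 | alternative 2 | allene–yne (allene axis undefined) | C#C[C@H](C)CC[C@@H](C(C)(C)O[Si](CC)(CC)CC)C=C=C(C)[C@H](CC(C)C)c1c(OC)cc(OC)cc1OC
A5 | alternative 3 | 2-alkylphloroglucinol with C11 triethylsilyl ether | CC(C)C[C@H](c1c(O)cc(O)cc1O)[C@@]1(C)CC[C@H]2C1=C[C@H](C(C)(C)O[Si](CC)(CC)CC)CC[C@H]2C
A6 | alternative 3 | methyl 3,5-dioxo ester on C9′ | CC(C)C[C@H](CC(=O)CC(=O)CC(=O)OC)[C@@]1(C)CC[C@H]2C1=C[C@H](C(C)(C)O[Si](CC)(CC)CC)CC[C@H]2C
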